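All constants were set for the occasion; the rest is arithmetic.

I began from the small charge of D, 0.0100 M, because I had to choose the charge of G for the next run and first wanted to know what D takes from L.

    L + G → X + E (k1 = 2.52 L mol⁻¹ s⁻¹)
    X ⇌ J (K2 = 2.17, k2 = 0.105 s⁻¹)
    X ⇌ Q (K3 = 2.1, k3 = 0.00653 s⁻¹)
    L + D → L.D (k4 = 15.0 L mol⁻¹ s⁻¹)

L 0.20 M; G 0.100 M; D 0.0100 M; time 40 min

- how much of the L has reacted by 40 min
- how much J there is at 40 min, in percent of the L charged
- how much Q there is at 40 min, in percent of the L charged

1. I compared the two steps that use L. Both rates carry [L], so their ratio at the start was k1[G]/(k4[D]), and step 1 ran 1.7 times as fast as step 4.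

2. I asked how that ratio drifted. [D] fell 5.95 times faster than [G] in relative terms, because k4, at 15.0 L mol⁻¹ s⁻¹, is larger than k1, at 2.52 L mol⁻¹ s⁻¹, so the ratio rose as the run went on.

3. The drift did not change the amounts, because each G and each D takes one L and the two charges together stayed below the charge of L. G and D were thus the limiting reagents.

4. Even at the lowest [L] these charges allow, the half-life of G was 0.0509 min, short against 40 min.

5. So I committed to a conversion of 55.0%, which I called the take-up: the charges of G and D summed, over the charge of L.

6. The forward half-lives of X by steps 2 and 3, 0.11 min and 1.77 min, were also short against 40 min. I therefore shared the 50.0% of L that went through X as 1 : 2.17 : 2.1 among X, J and Q, which gave J 20.6% and Q 19.9%.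

7. I decided that the next run would change the charge of G and leave the time as it was.

8. The forecast gave 55%, 20.6% and 19.9%, the same as mine, holding that “L is in excess and both G and D are used up within seconds”.

9. The simulation gave 55.0%, 20.6% and 19.9%.

In this flask, step 1 had 100% of its turnover up to 40 min behind it by 4.00 min, and the ratio of step 1 to step 4 had risen from 1.7 to 52 by 0.0282 min. At 40.0 min this flask held 0% of its G and 0% of its D, less than the 45% of its L, and the conversion of 55.0% stood beside a take-up of 55.0%. In the neighbour flask with 0.060 M of G, the take-up was 35.0% and the conversion was 35.0%.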